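The data stem from a simulated flask from invented constants; noise was put on by code.

**Two charges.** The ratio I read first was one of fractional rates. At 0.020 M the starting material was lost at 0.283 min⁻¹ by the reading at 0.500 min, and at 0.010 M at 0.280 min⁻¹ by the reading at 50.0 s. That is a ratio of 1.01, where a second-order loss gives 2.00. I carried their mean, 0.281 min⁻¹, as f, the share of c(starting material) lost per minute early on, an apparent first-order constant.

| flask | starting material | remark | time |
|---|---|---|---|
| south-east | 0.020 M | run made earlier |  |
| north-east | 0.010 M | run made earlier |  |
| dawn | 0.020 M | plug flow through a tube for 2.5 min, no back-mixing | 2.5 min |
| spring | 0.020 M | a single well-mixed tank run continuously and read at steady state, 2.5 min in it on average |  |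
| winter | 0.020 M | everything together in a closed stirred flask, run for 2.5 min | 2.5 min |

south-east run (percent of the starting material charged)

| time / min | target / % | starting material / % |
|---|---|---|
| 0.200 | 0.1 | 94.7 |
| 0.500 | 1.1 | 86.8 |
| 1.00 | 4.1 | 77.6 |
| 2.50 | 21.0 | 57.1 |

north-east run (percent of the starting material charged)

| time / s | target / % | starting material / % |
|---|---|---|
| 10.0 | 0 | 95.2 |
| 15.0 | 0.7 | 92.8 |
| 30.0 | 2.1 | 87.5 |
| 50.0 | 5.3 | 79.2 |

(readings scatter by 1 percentage point)

- the set-up with the highest amount of target at the outlet or at the end, in percent of the starting material put in ("none" if the first two lie within 2 percentage points) (dawn / spring / winter / none)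
- amount of target at the outlet or at the end, in percent of the starting material put in, dawn
- amount of target at the outlet or at the end, in percent of the starting material put in, spring
- amount of target at the outlet or at the end, in percent of the starting material put in, winter

- the stated concentrations are those of everything mixed, before any reaction; amounts are the same in each set-up
- the numbers in the tables scatter by 1 percentage point (one standard deviation)
- the earlier runs were made in a closed, stirred flask

**The charge.** By hand, the balance of starting material then reads: loss equals f times c. In that balance, turning the charge moves no percentage.

**The time.** By hand, f leaves 49.5% at 2.5 min, but the south-east run read 57.1%, which is more. So the loss of starting material in the south-east run slowed. That reading and its 21.0% of target leave 21.9% unseen.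

**The vessel.** Plug flow for 2.5 min repeats a closed flask run for that time at the same charge, so I put dawn and winter at the 21.0% of target that the south-east run read at 2.50 min. By hand, one first-order step in a tank with 2.5 min on average leaves 58.7% of starting material, which is more, so I put spring lower than dawn in target.

**The forecast.** It gave 21% for dawn, 19% for spring and 21% for winter, with best none: “With linear kinetics, concentration doesn't matter.”

**The result.** Dawn and winter gave 19.9% and 19.9%, spring 17.7%, so best is none, and the forecast held.

    starting material ⇌ intermediate A (K = 1.10, k = 0.00480 s⁻¹)
    intermediate A → intermediate B (k = 0.00690 s⁻¹)
    intermediate A → target (k = 0.00950 s⁻¹)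
    target ⇌ intermediate B (K = 0.370, k = 0.00270 s⁻¹)
    starting material + intermediate B → side product (k = 0.0240 M⁻¹ s⁻¹)

**The rates.** Dawn kept 55% of its starting material, above the 49.5% from f, and it held 10.8% of intermediate B and 0.458% of side product. At 0.982 min in dawn, the passing of starting material into intermediate A, its forward rate alone, used starting material 300 times as fast as the passing of starting material and intermediate B into side product did.

**Second flask.** For dawn left until 40 s, f gives 82.9% of starting material left; the computed flask holds 84%.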